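**Retrosynthetic overview** (phthalide numbering: C1 lactone carbonyl, C3 lactol carbon, C3a–C7a ring B; ring A is the benzoate)
1. Target 22 ⇐ (R)-acetate 21 ⇐ racemic lactol 20, by lipase dynamic acetylation and then enzymatic deacetylation. 20 ⇐ ester 17 by unmasking C3 (acetal), C1 (methyl ester) and the C7 oxygen (MOM). 17 ⇐ benzylic alcohol 13 + ring A acid 16 (Mitsunobu, C6–CH2–O bond).
2. Feature: ring B carries on three neighbouring carbons the C7 oxygen, C7a with the carboxyl carbon C1, and C3a with the acetal carbon C3. This is the 4-alkoxy / 5-carboxy / 6-substituent sequence of a 2-pyrone. C6 with its CH2O group is pyrone C3, and the C5(OMe)–C4(H) edge is 1,1-dimethoxyethene.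
3. Ring B ⇐ pyrone 8 + ketene acetal 9: [4+2] addition forming C5–C6 and C4–C3a, then loss of CO2 and MeOH.
4. Pyrone 8 ⇐ 2-(benzyloxymethyl)malonyl dichloride 5 + β-keto ester 6, then O-protection. The pyrone oxygen carries MOM instead of methyl, so that C7–OH is freed at the end by dilute acid and no Lewis-acid demethylation is needed next to the benzylic ester.
5. Ring order: pyrone ring (step 4), ring B (step 6), lactone ring of the phthalide (step 11); ring A is bought as 14.

Key step: step 6

Assumption: the C3 lactol equilibrates through the ring-opened 2-formylbenzoic acid; this is taken to be fast enough at 40 °C for step 13 and slow enough at 0–5 °C in a dry, base-free medium for 22 to be isolated as the (R)-enantiomer.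
Assumption: the lipase is taken to acylate the (R)-lactol, as the empirical size rule for secondary alcohols predicts; the sense must be confirmed on the first run. Compounds 10, 19 and 20 are racemic.

**Step 1**
Reactants: 1 diethyl malonate; 2 benzyl chloromethyl ether
Product: 3 diethyl 2-[(benzyloxy)methyl]malonate
Conditions: NaH (1.0 equiv), 1 (2.0 equiv), THF, 0 °C; then 2 (1.0 equiv), 0 °C → rt
Reagents that add atoms: none
Why: SN2 C-alkylation of sodium diethyl malonate by the α-chloro ether, in which the excess of malonate keeps the product protonated and so should suppress dialkylation and E1cB loss of benzyl alcoholate.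

**Step 2**
Reactants: 3 diethyl 2-[(benzyloxy)methyl]malonate
Product: 4 2-[(benzyloxy)methyl]malonic acid
Conditions: KOH (3 equiv), EtOH–H2O, 0 °C → rt; then 3 M HCl, 0 °C, to pH 1
Reagents that add atoms: potassium hydroxide, [K+].[OH-]
Why: ester saponification, run at or below room temperature and acidified cold because the substituted malonic acid decarboxylates on heating and forcing base could eliminate the β-benzyloxy group.

**Step 3**
Reactants: 4 2-[(benzyloxy)methyl]malonic acid
Product: 5 2-[(benzyloxy)methyl]malonyl dichloride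
Conditions: (COCl)2 (2.4 equiv), DMF (cat.), CH2Cl2, 0 °C → rt; evaporate, use crude at once
Reagents that add atoms: oxalyl chloride, O=C(Cl)C(Cl)=O
Why: acid chloride formation through the Vilsmeier-type chloroiminium species under cold, neutral conditions that a benzyl ether tolerates.

**Step 4**
Reactants: 5 2-[(benzyloxy)methyl]malonyl dichloride; 6 methyl 4,4-dimethoxy-3-oxobutanoate
Product: 7 methyl 3-[(benzyloxy)methyl]-6-(dimethoxymethyl)-4-hydroxy-2-oxo-2H-pyran-5-carboxylate
Conditions: 5 (1.1 equiv), CH2Cl2, 0 °C → 40 °C, slow N2 sweep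
Reagents that add atoms: none
Why: the known annulation of malonyl dichlorides with β-keto esters (C-acylation at the active methylene of 6, then lactonisation by the ketone enol oxygen) should give the 5-methoxycarbonyl-4-hydroxy-2-pyrone, and the acetal, sitting on an electron-poor carbon, should ionise too reluctantly to be lost to the HCl that is swept out.

**Step 5**
Reactants: 7 methyl 3-[(benzyloxy)methyl]-6-(dimethoxymethyl)-4-hydroxy-2-oxo-2H-pyran-5-carboxylate
Product: 8 methyl 3-[(benzyloxy)methyl]-6-(dimethoxymethyl)-4-(methoxymethoxy)-2-oxo-2H-pyran-5-carboxylate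
Conditions: MOMCl (1.3 equiv), iPr2NEt (1.5 equiv), CH2Cl2, 0 °C → rt
Reagents that add atoms: chloromethyl methyl ether, COCCl
Why: O-alkylation of the vinylogous carboxylic acid by a hard α-chloro ether should give the 4-alkoxy-2-pyrone (C3 is blocked), and installs the protecting group of the future C7 phenol.

**Step 6**
Reactants: 8 methyl 3-[(benzyloxy)methyl]-6-(dimethoxymethyl)-4-(methoxymethoxy)-2-oxo-2H-pyran-5-carboxylate; 9 1,1-dimethoxyethene
Product: 12 methyl 3-[(benzyloxy)methyl]-6-(dimethoxymethyl)-4-methoxy-2-(methoxymethoxy)benzoate, via bridged lactone cycloadduct 10 (not isolated), via dimethoxycyclohexadiene 11 (not isolated)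
Conditions: 9 (10 equiv), iPr2NEt (0.1 equiv), PhMe, sealed tube, 160 °C
Reagents that add atoms: none
Why: The nucleophilic CH2 of the ketene acetal bonds to pyrone C6 (β to the 5-ester and vinylogous to the lactone carbonyl) and its acetal carbon to pyrone C3, an inverse-electron-demand [4+2] addition (concerted but asynchronous, or stepwise through a zwitterion) that gives the 2-oxabicyclo[2.2.2]octenone 10. Cycloreversion of 10 expels CO2 to diene 11, and 1,2-elimination of methanol from its ketal carbon and the adjacent CH2 aromatises it to 12. The closest known reaction is the Diels–Alder/decarboxylation/aromatisation of 5-alkoxycarbonyl-2-pyrones with 1,1-dimethoxyethene to 4-methoxybenzoates. Ring B is closed as a six-membered carbocycle by this intermolecular [4+2] annulation, forming C5–C6 and C4–C3a of the target; the two bridgehead stereocentres of 10 are destroyed, so no stereocentre has to be controlled. The selectivity needed is the orientation of the unsymmetrical ketene acetal, secured by the polarisation of the pyrone (electrophilic at the ester-activated C6, nucleophilic at C3 next to the 4-alkoxy donor), which places the new methoxy group para to the ester. Both diene ends are fully substituted and the 4-alkoxy group lowers the reactivity, hence the large excess of 9, the sealed tube and the trace of hindered amine that keeps the acetals and the MOM group from acid.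

**Step 7**
Reactants: 12 methyl 3-[(benzyloxy)methyl]-6-(dimethoxymethyl)-4-methoxy-2-(methoxymethoxy)benzoate
Product: 13 methyl 6-(dimethoxymethyl)-3-(hydroxymethyl)-4-methoxy-2-(methoxymethoxy)benzoate
Conditions: H2 (1 atm), 10% Pd/C, EtOAc, rt
Reagents that add atoms: none
Why: catalytic hydrogenolysis should cleave the unhindered PhCH2–O bond, whereas the other benzylic C–O bond lies between two ortho substituents and adsorbs poorly, and the acetal, MOM ether and ester are inert in neutral ethyl acetate.

**Step 8**
Reactants: 14 methyl 2,4-dihydroxy-3,6-dimethylbenzoate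
Product: 15 methyl 2-hydroxy-4-methoxy-3,6-dimethylbenzoate
Conditions: MeI (1.05 equiv), K2CO3 (1.1 equiv), acetone, rt → 40 °C
Reagents that add atoms: iodomethane, CI
Why: Williamson methylation should be selective for the 4-OH, because the 2-OH is hydrogen-bonded to the ester carbonyl and flanked by the 3-methyl group.

**Step 9**
Reactants: 15 methyl 2-hydroxy-4-methoxy-3,6-dimethylbenzoate
Product: 16 2-hydroxy-4-methoxy-3,6-dimethylbenzoic acid
Conditions: KOH (4 M aq), DMSO, 80 °C; then 1 M HCl, 0 °C, to pH 2
Reagents that add atoms: potassium hydroxide, [K+].[OH-]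
Why: saponification of the hindered salicylate under forcing hydroxide, where the phenoxide-carboxylate dianion resists decarboxylation and cold acidification protects the free β-resorcylic-type acid.

**Step 10**
Reactants: 13 methyl 6-(dimethoxymethyl)-3-(hydroxymethyl)-4-methoxy-2-(methoxymethoxy)benzoate; 16 2-hydroxy-4-methoxy-3,6-dimethylbenzoic acid
Product: 17 [4-(dimethoxymethyl)-6-methoxy-3-(methoxycarbonyl)-2-(methoxymethoxy)phenyl]methyl 2-hydroxy-4-methoxy-3,6-dimethylbenzoate
Conditions: PPh3 (1.3 equiv), DIAD (1.3 equiv), THF, 0 °C → rt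
Reagents that add atoms: none
Why: Mitsunobu esterification, in which the carboxylate of the hindered acid attacks the primary benzylic alkoxyphosphonium carbon (hindrance on the acid side does not matter) and the chelated phenol is too weakly acidic to compete.

**Step 11**
Reactants: 17 [4-(dimethoxymethyl)-6-methoxy-3-(methoxycarbonyl)-2-(methoxymethoxy)phenyl]methyl 2-hydroxy-4-methoxy-3,6-dimethylbenzoate
Product: 19 [3-hydroxy-5-methoxy-7-(methoxymethoxy)-1-oxo-1,3-dihydroisobenzofuran-6-yl]methyl 2-hydroxy-4-methoxy-3,6-dimethylbenzoate (racemic), via formyl ester 18 (not isolated)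
Conditions: PPTS (0.2 equiv), THF–H2O, 40 °C; then LiOH (3 equiv), 0 °C; then 1 M HCl, 0 °C, to pH 3
Reagents that add atoms: water, O; lithium hydroxide, [Li+].[OH-]
Why: mild acetal hydrolysis frees the aldehyde while the aryl MOM ether survives, and the methyl ester ortho to it is then saponified at 0 °C by neighbouring-group participation (the aldehyde hydrate oxyanion attacks the ester and closes the 3-hydroxyphthalide), far faster than hydroxide can attack the doubly ortho-substituted ring A ester; with C7 still protected no phenoxide can expel the carboxylate as an ortho-quinone methide, and the lactol forms as a racemate.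

**Step 12**
Reactants: 19 [3-hydroxy-5-methoxy-7-(methoxymethoxy)-1-oxo-1,3-dihydroisobenzofuran-6-yl]methyl 2-hydroxy-4-methoxy-3,6-dimethylbenzoate (racemic)
Product: 20 [3,7-dihydroxy-5-methoxy-1-oxo-1,3-dihydroisobenzofuran-6-yl]methyl 2-hydroxy-4-methoxy-3,6-dimethylbenzoate (racemic)
Conditions: 2 M HCl, THF, rt → 35 °C; work-up without base
Reagents that add atoms: none
Why: acid hydrolysis of the phenolic MOM acetal, helped by the chelating lactone carbonyl, under dilute Brønsted acid that should leave the benzylic ester and the methyl ethers untouched; base is avoided from here on because a C7 phenoxide could eliminate the ring A carboxylate.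

**Step 13**
Reactants: 20 [3,7-dihydroxy-5-methoxy-1-oxo-1,3-dihydroisobenzofuran-6-yl]methyl 2-hydroxy-4-methoxy-3,6-dimethylbenzoate (racemic)
Product: 21 [(3R)-3-acetoxy-7-hydroxy-5-methoxy-1-oxo-1,3-dihydroisobenzofuran-6-yl]methyl 2-hydroxy-4-methoxy-3,6-dimethylbenzoate
Conditions: vinyl acetate (5 equiv), immobilised Burkholderia cepacia lipase (Amano PS-IM), MTBE–THF, 40 °C
Reagents that add atoms: vinyl acetate, C=COC(C)=O
Why: lipase-catalysed irreversible transesterification run as a dynamic kinetic resolution, the reaction type known for 5-hydroxy-2(5H)-furanones of which 20 is the benzo-fused analogue: the lactol enantiomers interconvert through the ring-opened aldehyde acid while the enzyme acylates only one, expected to be the (R)-lactol (fused arene as large and ring oxygen as medium substituent, as in (R)-indan-1-ol), so C3 is set by the enzyme and then locked as the acetate; the chelated phenols should not be acylated.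

**Step 14**
Reactants: 21 [(3R)-3-acetoxy-7-hydroxy-5-methoxy-1-oxo-1,3-dihydroisobenzofuran-6-yl]methyl 2-hydroxy-4-methoxy-3,6-dimethylbenzoate
Product: 22 [(3R)-3,7-dihydroxy-5-methoxy-1-oxo-1,3-dihydroisobenzofuran-6-yl]methyl 2-hydroxy-4-methoxy-3,6-dimethylbenzoate
Conditions: n-BuOH (5 equiv), immobilised Burkholderia cepacia lipase (Amano PS-IM), dry MTBE, 0–5 °C; filter, concentrate cold, crystallise
Reagents that add atoms: none
Why: lipase-catalysed alcoholysis breaks only the acyl–oxygen bond of the acetate, so the C3–O bond and the (R) configuration are retained, and the dry, base-free, cold medium is chosen to hold back ring–chain racemisation of the freed lactol; the hindered ring A ester is not a lipase substrate.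

**Compound list**
1 | diethyl malonate | CCOC(=O)CC(=O)OCC | starting material
2 | benzyl chloromethyl ether | ClCOCc1ccccc1 | starting material
3 | diethyl 2-[(benzyloxy)methyl]malonate | CCOC(=O)C(COCc1ccccc1)C(=O)OCC | intermediate
4 | 2-[(benzyloxy)methyl]malonic acid | OC(=O)C(COCc1ccccc1)C(O)=O | intermediate
5 | 2-[(benzyloxy)methyl]malonyl dichloride | ClC(=O)C(COCc1ccccc1)C(Cl)=O | intermediate
6 | methyl 4,4-dimethoxy-3-oxobutanoate | COC(=O)CC(=O)C(OC)OC | starting material
7 | methyl 3-[(benzyloxy)methyl]-6-(dimethoxymethyl)-4-hydroxy-2-oxo-2H-pyran-5-carboxylate | COC(=O)c1c(C(OC)OC)oc(=O)c(COCc2ccccc2)c1O | intermediate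
8 | methyl 3-[(benzyloxy)methyl]-6-(dimethoxymethyl)-4-(methoxymethoxy)-2-oxo-2H-pyran-5-carboxylate | COC(=O)c1c(C(OC)OC)oc(=O)c(COCc2ccccc2)c1OCOC | intermediate
9 | 1,1-dimethoxyethene | C=C(OC)OC | starting material
10 | methyl 4-[(benzyloxy)methyl]-1-(dimethoxymethyl)-8,8-dimethoxy-5-(methoxymethoxy)-3-oxo-2-oxabicyclo[2.2.2]oct-5-ene-6-carboxylate (racemic, not isolated) | COCOC1=C(C(=O)OC)C2(C(OC)OC)CC(OC)(OC)C1(COCc3ccccc3)C(=O)O2 | intermediate
11 | methyl 5-[(benzyloxy)methyl]-2-(dimethoxymethyl)-4,4-dimethoxy-6-(methoxymethoxy)cyclohexa-1,5-diene-1-carboxylate (not isolated) | COC(=O)C1=C(C(OC)OC)CC(OC)(OC)C(COCc2ccccc2)=C1OCOC | intermediate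
12 | methyl 3-[(benzyloxy)methyl]-6-(dimethoxymethyl)-4-methoxy-2-(methoxymethoxy)benzoate | COC(=O)c1c(C(OC)OC)cc(OC)c(COCc2ccccc2)c1OCOC | intermediate
13 | methyl 6-(dimethoxymethyl)-3-(hydroxymethyl)-4-methoxy-2-(methoxymethoxy)benzoate | COC(=O)c1c(C(OC)OC)cc(OC)c(CO)c1OCOC | intermediate
14 | methyl 2,4-dihydroxy-3,6-dimethylbenzoate | COC(=O)c1c(C)cc(O)c(C)c1O | starting material
15 | methyl 2-hydroxy-4-methoxy-3,6-dimethylbenzoate | COC(=O)c1c(C)cc(OC)c(C)c1O | intermediate
16 | 2-hydroxy-4-methoxy-3,6-dimethylbenzoic acid | COc1cc(C)c(C(=O)O)c(O)c1C | intermediate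
17 | [4-(dimethoxymethyl)-6-methoxy-3-(methoxycarbonyl)-2-(methoxymethoxy)phenyl]methyl 2-hydroxy-4-methoxy-3,6-dimethylbenzoate | COC(=O)c1c(C(OC)OC)cc(OC)c(COC(=O)c2c(C)cc(OC)c(C)c2O)c1OCOC | intermediate
18 | [4-formyl-6-methoxy-3-(methoxycarbonyl)-2-(methoxymethoxy)phenyl]methyl 2-hydroxy-4-methoxy-3,6-dimethylbenzoate (not isolated) | COC(=O)c1c(C=O)cc(OC)c(COC(=O)c2c(C)cc(OC)c(C)c2O)c1OCOC | intermediate
19 | [3-hydroxy-5-methoxy-7-(methoxymethoxy)-1-oxo-1,3-dihydroisobenzofuran-6-yl]methyl 2-hydroxy-4-methoxy-3,6-dimethylbenzoate (racemic) | COc1cc(C)c(C(=O)OCc2c(OC)cc3c(c2OCOC)C(=O)OC3O)c(O)c1C | intermediate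
20 | [3,7-dihydroxy-5-methoxy-1-oxo-1,3-dihydroisobenzofuran-6-yl]methyl 2-hydroxy-4-methoxy-3,6-dimethylbenzoate (racemic) | COc1cc(C)c(C(=O)OCc2c(OC)cc3c(c2O)C(=O)OC3O)c(O)c1C | intermediate
21 | [(3R)-3-acetoxy-7-hydroxy-5-methoxy-1-oxo-1,3-dihydroisobenzofuran-6-yl]methyl 2-hydroxy-4-methoxy-3,6-dimethylbenzoate | COc1cc(C)c(C(=O)OCc2c(OC)cc3c(c2O)C(=O)O[C@H]3OC(C)=O)c(O)c1C | intermediate
22 | [(3R)-3,7-dihydroxy-5-methoxy-1-oxo-1,3-dihydroisobenzofuran-6-yl]methyl 2-hydroxy-4-methoxy-3,6-dimethylbenzoate | COc1cc(C)c(C(=O)OCc2c(OC)cc3c(c2O)C(=O)O[C@H]3O)c(O)c1C | target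

Total step count: 14. Longest linear sequence: 12 steps (steps 1–7 and 10–14); steps 8 and 9 form the ring A branch.

**Steps most likely to fail**

Step 6. The cycloaddition may be too slow: both diene ends are fully substituted and the 4-alkoxy group makes the pyrone electron-richer, so oligomerisation of the ketene acetal and thermal decomposition could outrun ring formation. The fallback makes the diene electron-poorer. It sets out from 7, which is acylated with pivaloyl chloride (Et3N, CH2Cl2, 0 °C) to methyl 3-[(benzyloxy)methyl]-6-(dimethoxymethyl)-2-oxo-4-(pivaloyloxy)-2H-pyran-5-carboxylate F1. The acyloxy group is a far weaker donor than an alkoxy group, so cycloaddition with 9 should proceed at lower temperature with the same orientation. Loss of CO2 and methanol should then give methyl 3-[(benzyloxy)methyl]-6-(dimethoxymethyl)-4-methoxy-2-(pivaloyloxy)benzoate F2. Methanolysis (NaOMe, MeOH) frees methyl 3-[(benzyloxy)methyl]-6-(dimethoxymethyl)-2-hydroxy-4-methoxybenzoate F3, and MOMCl/NaH in DMF returns to the route at 12.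

Step 14. Configuration at C3 may be lost by ring–chain tautomerism of the freed lactol during alcoholysis, filtration and concentration. The same fallback serves if step 13 delivers the acetate with insufficient enantiomeric purity. It sets out from racemic 20 and replaces the chemical release by a physical resolution: preparative chiral-phase HPLC on an immobilised polysaccharide phase with an aprotic eluent (hexane–ethyl acetate) at 0–5 °C, fractions collected and evaporated cold. The unwanted enantiomer is re-equilibrated at 40 °C and recycled. The fallback arrives directly at 22 and makes no new compound (F0).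

Step 4. Acid-promoted loss of the dimethyl acetal, elimination of benzyl alcohol from the malonyl unit and self-condensation of the dichloride may outrun the annulation. The fallback is stepwise and base-mediated, and sets out from 3. Half-saponification (KOH, 1.0 equiv, EtOH, 0 °C) gives ethyl hydrogen 2-[(benzyloxy)methyl]malonate F4. Oxalyl chloride with catalytic DMF converts it into ethyl 2-[(benzyloxy)methyl]-3-chloro-3-oxopropanoate F5. This C-acylates the magnesium enolate of 6 (MgCl2, pyridine, CH2Cl2, 0 °C) to 1-ethyl 5-methyl 2-[(benzyloxy)methyl]-4-(2,2-dimethoxyacetyl)-3-oxopentanedioate F6. DBU in toluene at 80 °C then closes the enol oxygen onto the ethyl ester with loss of ethanol and returns to the route at 7.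

**Further compounds**
F1 | step 6 | methyl 3-[(benzyloxy)methyl]-6-(dimethoxymethyl)-2-oxo-4-(pivaloyloxy)-2H-pyran-5-carboxylate | COC(=O)c1c(C(OC)OC)oc(=O)c(COCc2ccccc2)c1OC(=O)C(C)(C)C
F2 | step 6 | methyl 3-[(benzyloxy)methyl]-6-(dimethoxymethyl)-4-methoxy-2-(pivaloyloxy)benzoate | COC(=O)c1c(C(OC)OC)cc(OC)c(COCc2ccccc2)c1OC(=O)C(C)(C)C
F3 | step 6 | methyl 3-[(benzyloxy)methyl]-6-(dimethoxymethyl)-2-hydroxy-4-methoxybenzoate | COC(=O)c1c(C(OC)OC)cc(OC)c(COCc2ccccc2)c1O
F0 | step 14 | none | none
F4 | step 4 | ethyl hydrogen 2-[(benzyloxy)methyl]malonate (racemic) | CCOC(=O)C(COCc1ccccc1)C(=O)O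
F5 | step 4 | ethyl 2-[(benzyloxy)methyl]-3-chloro-3-oxopropanoate (racemic) | CCOC(=O)C(COCc1ccccc1)C(Cl)=O
F6 | step 4 | 1-ethyl 5-methyl 2-[(benzyloxy)methyl]-4-(2,2-dimethoxyacetyl)-3-oxopentanedioate (racemic) | CCOC(=O)C(COCc1ccccc1)C(=O)C(C(=O)OC)C(=O)C(OC)OC
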